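The 21-membered cyclophane is cut at the bond between Cα of the (E)-cinnamamide and its carbonyl carbon. The step exploits the secondary amide that links the styryl carbon on ring B (the para-phenylene) to the tryptamine nitrogen. N–C(=O) is read as an isocyanate and Cα as an (E)-alkenylboronate. In one operation the side-chain azide of the open-chain precursor takes up CO2 (Staudinger/aza-Wittig). Rhodium-catalysed alkenyl transfer then closes the ring, delivering carbonyl carbon, amide and macrocycle with retained alkene geometry. The precursor already holds the (7R,8S)-erythro aryl ether unit. It is set by an auxiliary-controlled anti-aldol and locked as a dioxasilinane that turns both arms towards each other.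

Key step: step 9

Remark on numbering: C7 is the benzylic carbinol carbon, C8 the aryloxy-bearing carbon and C9 the CH2OH carbon. Ring A is the trioxygenated benzene and ring B the para-disubstituted benzene. TOM = CH2OSi(i-Pr)3. The target SMILES corresponds to (7R,8S), the erythro (anti) series.
Assumption: the anti-aldol of step 5 is taken to follow the magnesium-chelated Z-enolate model of N-acyl oxazolidinones, which with the (S)-auxiliary leads to (7R,8S).

Step 1
Reactants: 1 3,4-dihydroxy-5-methoxybenzaldehyde (5-hydroxyvanillin)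
Product: 2 3-hydroxy-5-methoxy-4-(TOM-oxy)benzaldehyde
Conditions: TOM-Cl (1.05 equiv), K2CO3 (1.0 equiv), DMF, 0 °C to rt
Reagents that add atoms: (triisopropylsiloxy)methyl chloride (TOM-Cl), ClCO[Si](C(C)C)(C(C)C)C(C)C
Why: Williamson-type O-alkylation with a chloromethyl ether: one equivalent of carbonate ionises only the 4-OH (para to the formyl group and clearly the more acidic), the acetal-type TOM group cannot migrate to the neighbouring O3 as a silyl or acyl group would, and it falls off with fluoride at the end.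

Step 2
Reactants: 2 3-hydroxy-5-methoxy-4-(TOM-oxy)benzaldehyde; 3 4-ethenylphenylboronic acid
Product: 4 3-(4-ethenylphenoxy)-5-methoxy-4-(TOM-oxy)benzaldehyde
Conditions: Cu(OAc)2 (20 mol %), pyridine (3 equiv), 4 Å MS, O2 (1 atm), CH2Cl2, rt
Reagents that add atoms: none
Why: Chan–Lam coupling: the free 3-OH is arylated through an aryl–copper phenoxide at room temperature, which tolerates the aldehyde, the styrene and the TOM acetal and installs ring B together with its vinyl handle.

Step 3
Reactants: 5 serotonin hydrochloride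
Product: 6 3-(2-azidoethyl)-1H-indol-5-ol
Conditions: imidazole-1-sulfonyl azide hydrogen sulfate (1.2 equiv), K2CO3, CuSO4·5H2O (1 mol %), MeOH, Ar, rt
Reagents that add atoms: imidazole-1-sulfonyl azide hydrogen sulfate, [N-]=[N+]=NS(=O)(=O)n1ccnc1.OS(O)(=O)=O
Why: Copper-catalysed diazo transfer turns the primary amine into the azide without touching the phenol or the indole N–H (argon keeps the 5-hydroxyindole from air oxidation), so nitrogen is masked by a group that needs no removal because it is the direct isocyanate precursor.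

Step 4
Reactants: 6 3-(2-azidoethyl)-1H-indol-5-ol; 7 (4S)-4-benzyl-3-(chloroacetyl)-1,3-oxazolidin-2-one
Product: 8 (4S)-3-({[3-(2-azidoethyl)-1H-indol-5-yl]oxy}acetyl)-4-benzyl-1,3-oxazolidin-2-one
Conditions: K2CO3 (1.5 equiv), NaI (10 mol %), acetone, rt
Reagents that add atoms: none
Why: Williamson ether synthesis by iodide-assisted SN2 displacement at the α-halo imide: carbonate deprotonates the phenol only, not the indole N–H, and the mild anhydrous base leaves the imide intact.

Step 5
Reactants: 8 aryloxyacetyl imide; 4 3-(4-ethenylphenoxy)-5-methoxy-4-(TOM-oxy)benzaldehyde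
Product: 10 (4S)-3-[(2R,3R)-2-{[3-(2-azidoethyl)-1H-indol-5-yl]oxy}-3-[3-(4-ethenylphenoxy)-5-methoxy-4-(TOM-oxy)phenyl]-3-hydroxypropanoyl]-4-benzyl-1,3-oxazolidin-2-one (anti-aldol adduct), via trimethylsilyl ether 9 (not isolated)
Conditions: MgCl2 (20 mol %), Et3N (2 equiv), Me3SiCl (1.5 equiv), EtOAc, rt; then TFA (cat.), MeOH, 0 °C
Reagents that add atoms: none
Why: Magnesium-halide-catalysed direct anti-aldol of an N-acyl oxazolidinone (Evans anti-aldol) with a non-enolisable aromatic aldehyde: soft enolisation gives the magnesium-chelated Z-enolate, the benzyl group shields one face so that C8 is set in the sense of auxiliary-controlled alkylations, the boat-like transition state places O7 anti to O8 (C7 becomes R), and silylation of the aldolate makes the addition irreversible under conditions mild enough for indole N–H, azide, styrene and TOM group.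

Step 6
Reactants: 10 anti-aldol adduct
Product: 11 (1R,2S)-2-{[3-(2-azidoethyl)-1H-indol-5-yl]oxy}-1-[3-(4-ethenylphenoxy)-5-methoxy-4-(TOM-oxy)phenyl]propane-1,3-diol
Conditions: LiBH4 (2 equiv), H2O (2 equiv), Et2O–THF, 0 °C
Reagents that add atoms: none
Why: Reductive cleavage of the N-acyl oxazolidinone with LiBH4 delivers C9 as CH2OH and returns the auxiliary, is fast enough at 0 °C to outrun retro-aldol cleavage and leaves azide, styrene, TOM group and both stereocentres untouched.

Step 7
Reactants: 11 erythro 1,3-diol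
Product: 12 (4R,5S)-5-{[3-(2-azidoethyl)-1H-indol-5-yl]oxy}-2,2-di-tert-butyl-4-[3-(4-ethenylphenoxy)-5-methoxy-4-(TOM-oxy)phenyl]-1,3,2-dioxasilinane
Conditions: t-Bu2Si(OTf)2 (1.1 equiv), 2,6-lutidine (3 equiv), CH2Cl2, 0 °C
Reagents that add atoms: di-tert-butylsilyl bis(trifluoromethanesulfonate), CC(C)(C)[Si](OS(=O)(=O)C(F)(F)F)(OS(=O)(=O)C(F)(F)F)C(C)(C)C
Why: Cyclic silylene protection of a 1,3-diol: the erythro diol closes to a chair 1,3,2-dioxasilinane with ring A (on C7) and the indolyloxy group (on C8) both equatorial, which masks both hydroxyl groups against the isocyanate with one fluoride-labile group and pre-organises the seco compound.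

Step 8
Reactants: 12 styrene dioxasilinane; 13 vinylboronic acid pinacol ester
Product: 14 (E)-alkenylboronate: 12 in which the ethenyl group of ring B has become (E)-2-(4,4,5,5-tetramethyl-1,3,2-dioxaborolan-2-yl)ethenyl
Conditions: 13 (3 equiv), second-generation Hoveyda–Grubbs catalyst (5 mol %), CH2Cl2, 40 °C
Reagents that add atoms: none
Why: Olefin cross-metathesis of a styrene with a vinylboronate, a pairing known to be strongly E-selective for steric reasons, and the phosphine-free catalyst avoids a Staudinger reaction with the azide.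

Step 9
Reactants: 14 azido (E)-alkenylboronate
Product: 17 protected (7R,8S)-macrolactam (the target with O4 of ring A as TOM ether and O7/O9 bridged by Si(t-Bu)2), via iminophosphorane 15 (not isolated), via isocyanate 16 (not isolated)
Conditions: PPh3 (1.0 equiv), CO2 (5 bar), THF, rt to 40 °C; vent, Ar purge; then slow addition (12 h) to [Rh(OH)(cod)]2 (5 mol %), H2O (5 equiv), THF, 40 °C, final 1 mM
Reagents that add atoms: carbon dioxide, O=C=O
Why: PPh3 converts the azide with loss of N2 into iminophosphorane 15, whose aza-Wittig reaction with CO2 gives isocyanate 16 and Ph3P=O; after CO2 is purged (so that the alkenyl-rhodium is not carboxylated), Rh–OH takes over the (E)-alkenyl group from boron with retention, the tethered N=C unit inserts into the Rh–C bond to form the Cα–C(=O) bond, and water protonates the rhodium amidate to release the secondary amide and Rh–OH. The closest known reaction types are the Staudinger/aza-Wittig synthesis of isocyanates from azides and CO2 and the intermolecular addition of aryl- and alkenylboronic acids to isocyanates under monovalent rhodium catalysis, used here in a ring-closing sense. One ring is closed, the 21-membered macrolactam, by attack at the sp carbon of N=C=O with the C=N bond inside and the C=O bond outside the new ring (formally 21-endo-dig). No stereocentre is created: the E geometry fixed in step 8 is carried through because transmetalation and insertion are stereoretentive, and C7 and C8 are not touched under these neutral conditions. The step needs ring closure to win over oligomerisation and the isocyanate to meet no other nucleophile: slow addition keeps 16 near millimolar, the chair dioxasilinane holds ring A on C7 and the indolyloxy group on C8 equatorial and gauche so that both arms point the same way, all three hydroxyl groups are masked, and the indole N–H is too weakly nucleophilic to add.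

Step 10
Reactants: 17 protected macrolactam
Product: 18 CNP0276372.1 (target, 7R,8S, E)
Conditions: Bu4NF (4 equiv), AcOH (4 equiv), THF, 0 °C to rt
Reagents that add atoms: none
Why: Fluoride-induced desilylation: the silylene is cleaved to the 1,3-diol and the TOM group loses its silyl cap to give an aryl hemiacetal that expels formaldehyde, while the acetic acid buffer prevents phenoxide-driven quinone methide formation so that C7 and C8 keep their configuration.

Compound list
1 | 3,4-dihydroxy-5-methoxybenzaldehyde | COc1cc(C=O)cc(O)c1O | starting material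
2 | 3-hydroxy-5-methoxy-4-(TOM-oxy)benzaldehyde | COc1cc(C=O)cc(O)c1OCO[Si](C(C)C)(C(C)C)C(C)C | intermediate
3 | 4-ethenylphenylboronic acid | OB(O)c1ccc(C=C)cc1 | starting material
4 | 3-(4-ethenylphenoxy)-5-methoxy-4-(TOM-oxy)benzaldehyde | COc1cc(C=O)cc(Oc2ccc(C=C)cc2)c1OCO[Si](C(C)C)(C(C)C)C(C)C | intermediate
5 | serotonin hydrochloride | NCCc1c[nH]c2ccc(O)cc12.Cl | starting material
6 | 3-(2-azidoethyl)-1H-indol-5-ol | [N-]=[N+]=NCCc1c[nH]c2ccc(O)cc12 | intermediate
7 | (4S)-4-benzyl-3-(chloroacetyl)-1,3-oxazolidin-2-one | O=C1OC[C@H](Cc2ccccc2)N1C(=O)CCl | starting material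
8 | (4S)-3-({[3-(2-azidoethyl)-1H-indol-5-yl]oxy}acetyl)-4-benzyl-1,3-oxazolidin-2-one | O=C1OC[C@H](Cc2ccccc2)N1C(=O)COc1ccc2[nH]cc(CCN=[N+]=[N-])c2c1 | intermediate
9 | O7-trimethylsilyl ether of the (2R,3R) anti-aldol adduct | O=C1OC[C@H](Cc2ccccc2)N1C(=O)[C@H](Oc1ccc2[nH]cc(CCN=[N+]=[N-])c2c1)[C@H](O[Si](C)(C)C)c1cc(OC)c(OCO[Si](C(C)C)(C(C)C)C(C)C)c(Oc2ccc(C=C)cc2)c1 | intermediate
10 | (4S)-imide of the (2R,3R)-2-aryloxy-3-aryl-3-hydroxypropanoic acid (anti-aldol adduct) | O=C1OC[C@H](Cc2ccccc2)N1C(=O)[C@H](Oc1ccc2[nH]cc(CCN=[N+]=[N-])c2c1)[C@H](O)c1cc(OC)c(OCO[Si](C(C)C)(C(C)C)C(C)C)c(Oc2ccc(C=C)cc2)c1 | intermediate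
11 | (1R,2S)-2-{[3-(2-azidoethyl)-1H-indol-5-yl]oxy}-1-[3-(4-ethenylphenoxy)-5-methoxy-4-(TOM-oxy)phenyl]propane-1,3-diol | OC[C@H](Oc1ccc2[nH]cc(CCN=[N+]=[N-])c2c1)[C@H](O)c1cc(OC)c(OCO[Si](C(C)C)(C(C)C)C(C)C)c(Oc2ccc(C=C)cc2)c1 | intermediate
12 | (4R,5S)-2,2-di-tert-butyl-1,3,2-dioxasilinane of 11 | CC(C)(C)[Si]1(C(C)(C)C)OC[C@H](Oc2ccc3[nH]cc(CCN=[N+]=[N-])c3c2)[C@@H](c2cc(OC)c(OCO[Si](C(C)C)(C(C)C)C(C)C)c(Oc3ccc(C=C)cc3)c2)O1 | intermediate
13 | vinylboronic acid pinacol ester | C=CB1OC(C)(C)C(C)(C)O1 | starting material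
14 | azido (E)-alkenylboronate | CC(C)(C)[Si]1(C(C)(C)C)OC[C@H](Oc2ccc3[nH]cc(CCN=[N+]=[N-])c3c2)[C@@H](c2cc(OC)c(OCO[Si](C(C)C)(C(C)C)C(C)C)c(Oc3ccc(/C=C/B4OC(C)(C)C(C)(C)O4)cc3)c2)O1 | intermediate
15 | N-alkyl triphenyliminophosphorane of 14 | CC(C)(C)[Si]1(C(C)(C)C)OC[C@H](Oc2ccc3[nH]cc(CCN=P(c4ccccc4)(c4ccccc4)c4ccccc4)c3c2)[C@@H](c2cc(OC)c(OCO[Si](C(C)C)(C(C)C)C(C)C)c(Oc3ccc(/C=C/B4OC(C)(C)C(C)(C)O4)cc3)c2)O1 | intermediate
16 | isocyanato (E)-alkenylboronate | CC(C)(C)[Si]1(C(C)(C)C)OC[C@H](Oc2ccc3[nH]cc(CCN=C=O)c3c2)[C@@H](c2cc(OC)c(OCO[Si](C(C)C)(C(C)C)C(C)C)c(Oc3ccc(/C=C/B4OC(C)(C)C(C)(C)O4)cc3)c2)O1 | intermediate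
17 | protected (7R,8S,E)-macrolactam | COc1cc2cc(c1OCO[Si](C(C)C)(C(C)C)C(C)C)Oc1ccc(cc1)/C=C/C(=O)NCCc1c[nH]c3ccc(cc13)O[C@H]4CO[Si](C(C)(C)C)(C(C)(C)C)O[C@H]24 | intermediate
18 | CNP0276372.1 | COc1cc2cc(c1O)Oc1ccc(cc1)/C=C/C(=O)NCCc1c[nH]c3ccc(cc13)O[C@@H](CO)[C@@H]2O | target

Total step count: 10. Longest linear sequence: 8 steps (3, 4, 5, 6, 7, 8, 9, 10, or equally 1, 2, 5, 6, 7, 8, 9, 10).

Steps most likely to fail

Step 9. Four processes may erode the closure:
- intermolecular alkenyl transfer leading to oligomers;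
- hydrolysis of the isocyanate followed by urea formation;
- condensation of 15 with 16 to a carbodiimide;
- slow boron-to-rhodium transfer from the pinacol ester, ending in protodeboronation.

The fallback sets out from 14 and comes back at 17. Iododeboronation (I2, NaOH, THF) would give the azido (E)-alkenyl iodide F1. Staudinger reduction (PPh3, THF–H2O) would then give the amino (E)-alkenyl iodide F2. Carbonylative macrolactamisation under zerovalent palladium catalysis (Pd(PPh3)4, CO 1 atm, Et3N, MeCN–THF, 60 °C, high dilution) would build the same Cα–C(=O) bond by CO insertion into the alkenyl–palladium bond. The ring closes in the same operation by capture of the acyl-palladium with the amine.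

Step 5. The α-aryloxy group may disturb the chelated enolate, which would give poor anti/syn or facial selectivity. Retro-aldol equilibration before silylation may erode it further. The fallback sets out from 6 and 4 and comes back at 11.
- Alkylation of 6 with (4R)-4-benzyl-3-(chloroacetyl)-1,3-oxazolidin-2-one (K2CO3, NaI, acetone) gives the enantiomeric-auxiliary imide F3.
- The boron-mediated Evans syn-aldol (Bu2BOTf, Et3N, CH2Cl2, −78 to 0 °C, then 4) sets C8 correctly through the closed chair transition state and gives the (2R,3S) syn adduct F4.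
- Mitsunobu inversion at C7 (4-nitrobenzoic acid, PPh3, DIAD, THF) gives the (2R,3R) 4-nitrobenzoate F5.
- LiBH4 cleaves ester and imide together to diol 11.

Step 2. Arylation of the ortho-substituted phenol may be slow, so that protodeboronation, oxidative hydroxylation or homocoupling of the boronic acid consumes 3. The fallback sets out from 2 and comes back at 4. It is an Ullmann-type ether synthesis under monovalent copper catalysis in an inert atmosphere, with an aryl halide in place of the boronic acid: 1-bromo-4-ethenylbenzene, CuI, N,N-dimethylglycine, Cs2CO3, dioxane, 90 °C, with a radical inhibitor. It makes no new compound.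

Further compounds
F1 | step 9 | azido (E)-alkenyl iodide | CC(C)(C)[Si]1(C(C)(C)C)OC[C@H](Oc2ccc3[nH]cc(CCN=[N+]=[N-])c3c2)[C@@H](c2cc(OC)c(OCO[Si](C(C)C)(C(C)C)C(C)C)c(Oc3ccc(/C=C/I)cc3)c2)O1
F2 | step 9 | amino (E)-alkenyl iodide | CC(C)(C)[Si]1(C(C)(C)C)OC[C@H](Oc2ccc3[nH]cc(CCN)c3c2)[C@@H](c2cc(OC)c(OCO[Si](C(C)C)(C(C)C)C(C)C)c(Oc3ccc(/C=C/I)cc3)c2)O1
F3 | step 5 | (4R)-3-({[3-(2-azidoethyl)-1H-indol-5-yl]oxy}acetyl)-4-benzyl-1,3-oxazolidin-2-one | O=C1OC[C@@H](Cc2ccccc2)N1C(=O)COc1ccc2[nH]cc(CCN=[N+]=[N-])c2c1
F4 | step 5 | (4R)-imide of the (2R,3S) syn-aldol adduct | O=C1OC[C@@H](Cc2ccccc2)N1C(=O)[C@H](Oc1ccc2[nH]cc(CCN=[N+]=[N-])c2c1)[C@@H](O)c1cc(OC)c(OCO[Si](C(C)C)(C(C)C)C(C)C)c(Oc2ccc(C=C)cc2)c1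
F5 | step 5 | (4R)-imide of the (2R,3R) 3-(4-nitrobenzoyloxy) compound | O=C1OC[C@@H](Cc2ccccc2)N1C(=O)[C@H](Oc1ccc2[nH]cc(CCN=[N+]=[N-])c2c1)[C@H](OC(=O)c1ccc(cc1)[N+]([O-])=O)c1cc(OC)c(OCO[Si](C(C)C)(C(C)C)C(C)C)c(Oc2ccc(C=C)cc2)c1
F0 | step 2 | none | none
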